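## Structural features

The target (17) is 3-bromo-12H-pyrido[1,2-a:3,4-b']diindole-13-carbaldehyde, a flat, fully aromatic pentacycle with no stereocentre, so no stereocentres stand next to each other.

- Ring A is the benzo ring C7b–C11a and ring B the pyrrole ring (C7a, C7b, C11a, N12–H, C12a); together they form one indole.
- Ring C is the pyridine-type ring (N5, C6, C7, C7a, C12a, C12b).
- Ring D is the pyrrole ring (N5, C4a, C13a, C13, C12b) and ring E the bromobenzo ring (C13a, C1, C2, C3, C4, C4a); together they form a second indole whose nitrogen N5 is the bridgehead shared with ring C.

The substituents are the aldehyde on C13, bromine on C3 and the free N12–H. The fragile points are the electron-rich indolizine-type core, which is easily oxidised or protonated at C13, and the aryl bromide, which does not tolerate low-valent metals or hydrogenolysis. The real difficulty is regiochemical: bromine must sit on C3, meta to N5, a position that late electrophilic bromination would not find. The full oxidation level must also be reached without over-oxidation. The key step exploits the fusion of ring E to ring D through C13a–C4a, with N5 on C4a and bromine on C3. This is the imprint of a 2-amino-4-bromofuran whose C2 and C5 become C4a and C2.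

## Logic of the disconnections

**17 to 15.** The C13–CHO bond is cut. C13 is the enamine-type β-carbon of ring D and the most nucleophilic carbon of the core, so the formyl group goes on last. This keeps the aldehyde away from the hydride and the quinone used earlier. The forward step must hit C13 and not N12, C6 or C7.

**15 to 13, through 14.** No skeletal bond is cut; four hydrogens are added back at C12b/C13 and at C6/C7. This leads to a non-planar compound in which N5 is an ordinary aniline nitrogen and ring D is an indoline, which is what the key step delivers. The forward step needs a hydride acceptor that removes two molecules of hydrogen in sequence, leaves C3–Br alone and stops at 15.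

**13 to 12.** The C6 methylene is traced back to a lactam carbonyl. The acyl group on N5 is what tames the aminofuran and allows the N–furan coupling, so it is carried through the key step and removed directly afterwards. An order in which ring D is aromatised first and the resulting N-acylindole is partly reduced and dehydrated under acid was weighed and set aside. Its hemiaminal can open to an aldehyde that C13 could capture to form a carbazole, and the lactam could rest as its hydroxy-aromatic tautomer. Reducing at the indoline stage avoids both. The forward step must spare the aryl bromide and the indole.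

**12 to 8 (key disconnection).** The bonds C4a–C13a and C2–C1 are cut and water is added back. Rings D and E open to a furan on N5 and a terminal alkene on C12b. This traces two rings and the entire bromoarene regiochemistry to a monocyclic furan. The forward step requires an unactivated alkene to add thermally and the oxygen bridge to open towards the arene with the bromine kept. In 8 the indole nitrogen carries a Boc group that is shed within the same operation.

**8 to 7 and 2.** The N5–C4a bond (lactam nitrogen to furan C2) is cut. An iodide at furan C2 beside a bromide at C4 lets the halogen, not the ring position, decide where nitrogen enters. This is why 2 is preferred to a dibromofuran. The forward step asks a hindered lactam nitrogen to couple while the indole nitrogen stays silent.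

**7 to 6.** The carbamate on the indole nitrogen is removed. It is there because copper also arylates indole N–H, and one extra step is judged cheaper than a mixture at the coupling. The forward step must acylate the indole nitrogen and not the lactam nitrogen.

**6 to 3 and 4.** The N5–C12b and C12a–C12b bonds are cut, with C12b as the aldehyde carbon of 4. Ring C then forms in one operation from a purchasable amide. The forward step must keep the β,γ-double bond out of conjugation.

**2 to 1.** The C–I bond is traced back to the carboxyl group, which marks furan C2 while the bromine of the purchased acid is already on C4. The forward step needs ipso substitution and not attack at the free C5–H.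

## Other disconnections considered

**Alternative 1:** The cut is the C7a=C12a bond of ring B. It leads back to the oxo-amide N-{2-[3-(tert-butyldimethylsilyloxy)propanoyl]phenyl}-6-bromo-1H-indole-2-carboxamide A1. In the forward key step, low-valent titanium from TiCl3 and zinc would couple the ketone carbon with the anilide carbonyl carbon and close ring B. The product would be the biindole 6-bromo-3'-[2-(tert-butyldimethylsilyloxy)ethyl]-1H,1'H-2,2'-biindole A2. Desilylation, activation of the alcohol and N-alkylation at the bromoindole nitrogen would then close ring C to 14, followed by one dehydrogenation to 15 and formylation to 17.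

- In its favour: the bromine position is bought with the bromoindole half, which makes it the equal of the chosen plan in regiochemical certainty. Rings D and E are aromatic from the start, so only one dehydrogenation is needed; here it is the better plan. Nothing is heated above reflux, again an advantage.
- Against it: the titanium reagent is a strong reductant used in excess and could attack the C–Br bond. The aminoketone half needs its own multistep preparation. Four operations remain after the key step. The activated 2-(indol-3-yl)ethyl unit could eliminate or spirocyclise at indole C3 before nitrogen closes ring C.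
- Comparison: the alternative forms one bond and one ring in its key step, against two bonds and two rings in the chosen plan. Its estimated length is about one or two operations longer.

**Alternative 2:** The cuts are N12–C12a and C12a–C12b. They lead back to the dibromoalkene 2-[1,1-dibromo-4-(6-bromo-1H-indol-1-yl)but-1-en-2-yl]aniline A3. In the forward key step, Pd(OAc)2 with an electron-rich phosphine and K3PO4 would join the aniline nitrogen to one vinylic C–Br bond. The second vinylic C–Br bond would then arylate C2–H of the tethered bromoindole. Rings B and C would close to give 3-bromo-6,7-dihydro-12H-pyrido[1,2-a:3,4-b']diindole A4, which is identical with 14.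

- In its favour: two rings and two bonds form in one catalytic operation, the equal of the chosen key step. It lands directly on 14, so only one dehydrogenation and the formylation remain; this endgame is shorter than the chosen one.
- Against it: A3 holds three C–Br bonds. Zerovalent palladium with an electron-rich phosphine, at the temperature a C–H arylation needs, would have to leave the aryl bromide alone, and the target must keep that bromine. The tetrasubstituted dibromoalkene would have to come from dibromo-olefination of an aryl alkyl ketone, which is sluggish.
- Comparison: the overall length should be equal or one step shorter. The mechanistic risk sits on the very atom that defines the target. The chosen plan never exposes C3–Br to palladium and couples through an iodide with a copper catalyst at moderate temperature.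

**Alternative 3:** The cuts are N5–C12b and N5–C6. They lead back to the pyrylium salt 1-(4-bromo-2-nitrobenzyl)-9H-pyrano[3,4-b]indol-2-ium tetrafluoroborate A5. In the forward key step, reduction of the nitro group would free an aniline that adds to pyrylium C1 and closes the five-membered ring D. The pyran would open and the nitrogen would reclose on the former C3 with loss of water. Loss of a C13 proton would give 3-bromo-12H-pyrido[1,2-a:3,4-b']diindole A6, which is identical with 15.

- In its favour: the aromatic core is reached with no dehydrogenation step, which is better redox economy than the chosen plan. Only the formylation would remain, the shortest endgame of all. The bromine is fixed by the benzyl building block, the equal of the chosen plan.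
- Against it: A5 needs a 1,5-dicarbonyl precursor of the 2-acylindol-3-ylacetaldehyde type and a strongly acidic cyclodehydration. Its methylene between the nitroarene and the pyrylium ring is very acidic and invites anhydrobase formation and self-condensation. The reductant would have to reduce the nitro group without one-electron reduction of the pyrylium ring or loss of bromine.
- Comparison: this is the shortest plan on paper. Its risk is concentrated in making and handling a reactive cationic intermediate. The chosen plan runs through neutral, isolable compounds and a cycloaddition class with close analogy.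

Key step: step 5

Remark: compounds 6–8 are numbered as pyrido[3,4-b]indoles and 9–17 as pyrido[1,2-a:3,4-b']diindoles. C12b (C1 of the β-carbolinone) is the only stereocentre of the isolated intermediates; it is carried as the racemate and erased in step 7.

Remark: the precursor and the product of the key step are carried with a Boc group on the indole nitrogen (8 and 11); 12 is the unprotected product. Mapping the atoms of 8 onto 12 and 17 revealed no structural error: furan C4 becomes C3.

Remark: 1, 3 and 4 are assumed to be purchasable.

## Route

Step 1
Reactants: 1 4-bromofuran-2-carboxylic acid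
Product: 2 4-bromo-2-iodofuran
Conditions: I2 (3 equiv), K3PO4 (1 equiv), MeCN, 100 °C (sealed tube, dark); aq Na2S2O3
Reagents that add atoms: iodine, II
Why: Ipso-iododecarboxylation of a heteroaromatic carboxylate (transition-metal-free decarboxylative iodination): the furoate is iodinated at the carboxyl-bearing α-carbon and loses CO2, the C4 bromine is untouched, and the iodide marks C2 for the C–N coupling.

Step 2
Reactants: 3 indole-3-acetamide; 4 but-3-enal diethyl acetal
Product: 6 1-allyl-1,2,4,9-tetrahydro-3H-pyrido[3,4-b]indol-3-one (racemic), via N-acyl N,O-acetal 5 (not isolated)
Conditions: TFA (5 equiv), CH2Cl2, 0 °C to rt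
Reagents that add atoms: none
Why: N-acyl Pictet–Spengler reaction (intramolecular amidoalkylation): the acetal ionises, the primary amide gives 5 and then an N-acyliminium ion that indole C2 attacks in a 6-endo closure (attack of C2 first and capture by nitrogen leads to the same ring); the acetal and the low temperature are chosen to keep the double bond out of conjugation, and C12b forms as the racemate, which is acceptable because it is erased later.

Step 3
Reactants: 6 1-allyl-1,2,4,9-tetrahydro-3H-pyrido[3,4-b]indol-3-one
Product: 7 tert-butyl 1-allyl-3-oxo-1,2,3,4-tetrahydro-9H-pyrido[3,4-b]indole-9-carboxylate (racemic)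
Conditions: Boc2O (1.05 equiv), DMAP (0.1 equiv), MeCN, 0 °C to rt
Reagents that add atoms: di-tert-butyl dicarbonate, CC(C)(C)OC(=O)OC(=O)OC(C)(C)C
Why: DMAP-catalysed carbamate formation at the indole nitrogen, the more acidic N–H by several pKa units; one equivalent of Boc2O should leave the hindered lactam N–H free and removes the indole nitrogen as a competing nucleophile in the copper coupling.

Step 4
Reactants: 7 tert-butyl 1-allyl-3-oxo-1,2,3,4-tetrahydro-9H-pyrido[3,4-b]indole-9-carboxylate; 2 4-bromo-2-iodofuran
Product: 8 tert-butyl 1-allyl-2-(4-bromofuran-2-yl)-3-oxo-1,2,3,4-tetrahydro-9H-pyrido[3,4-b]indole-9-carboxylate (racemic)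
Conditions: CuI (10 mol %), N,N'-dimethylethylenediamine (20 mol %), K3PO4, 1,4-dioxane, 70 °C
Reagents that add atoms: none
Why: Goldberg-type copper-catalysed amidation of a halofuran with a lactam: the copper amidate engages the C2–I bond far faster than the C4–Br bond, so the halogen fixes the site of N–C bond formation and the temperature can stay below that at which aryl bromides couple or 8 cyclises.

Step 5
Reactants: 8 tert-butyl 1-allyl-2-(4-bromofuran-2-yl)-3-oxo-1,2,3,4-tetrahydro-9H-pyrido[3,4-b]indole-9-carboxylate
Product: 12 3-bromo-7,12,12b,13-tetrahydro-6H-pyrido[1,2-a:3,4-b']diindol-6-one (racemic), via oxygen-bridged cycloadduct 9 (not isolated), via hydroxy cyclohexadiene 10 (not isolated), via N12-Boc indoline lactam 11 (not isolated)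
Conditions: PhMe, 165 °C (sealed tube); concentrate; TFA, CH2Cl2, 0 °C to rt
Reagents that add atoms: none
Why: This is the intramolecular Diels–Alder reaction of a 2-amidofuran with a tethered unactivated alkene, a known route to indolines. The furan C2–C5 diene adds to the terminal alkene, and the short link from N5 (C12b, C13) allows only the fused mode, so furan C2 bonds the internal alkene carbon (C4a–C13a; ring D, five-membered, closed as the tether ring) and furan C5 bonds the terminal carbon (C2–C1; ring E, six-membered, closed as the cycloaddition ring), giving 9. The lone pair of N5 then expels the bridging oxygen from C4a, the zwitterion loses the C13a proton to give 10, and elimination of water across C1–C2 aromatises ring E to 11; this irreversible sequence drains the reversible cycloaddition. No new stereocentre survives, because C2, C4a and C13a of 9 become sp2 and C12b is carried over as the racemate, so neither exo/endo nor facial selectivity matters. The selectivities needed are the fused regiochemistry (fixed by the tether length), bromine on C3 (fixed because furan C4 becomes C3) and proton loss with dehydration in preference to a hydride shift to a ketone (favoured because C13a carries a hydrogen). TFA then completes any unfinished dehydration and cleaves whatever indole carbamate survives the heating.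

Step 6
Reactants: 12 3-bromo-7,12,12b,13-tetrahydro-6H-pyrido[1,2-a:3,4-b']diindol-6-one
Product: 13 3-bromo-6,7,12b,13-tetrahydro-12H-pyrido[1,2-a:3,4-b']diindole (racemic)
Conditions: BH3·THF (3 equiv), THF, 0 °C to reflux; MeOH, reflux
Reagents that add atoms: none
Why: Borane reduction of a tertiary anilide lactam to the amine; BH3 leaves the aryl bromide and the indole untouched, and removing the carbonyl while N5 is still an indoline nitrogen avoids the ring opening that an N-acylindole hemiaminal would invite.

Step 7
Reactants: 13 3-bromo-6,7,12b,13-tetrahydro-12H-pyrido[1,2-a:3,4-b']diindole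
Product: 15 3-bromo-12H-pyrido[1,2-a:3,4-b']diindole, via 6,7-dihydro compound 14 (not isolated)
Conditions: DDQ (2.1 equiv), 1,4-dioxane (dry), rt then 80 °C
Reagents that add atoms: none
Why: Quinone dehydrogenation: DDQ takes hydride from C12b (α to N5 and to indole C2) and loss of a C13 proton gives indole 14, then takes hydride from the indol-3-ylic C7 and loss of a C6 proton aromatises ring C; the aryl bromide is inert to DDQ and dry conditions suppress oxygenation at C7.

Step 8
Reactants: 15 3-bromo-12H-pyrido[1,2-a:3,4-b']diindole
Product: 17 3-bromo-12H-pyrido[1,2-a:3,4-b']diindole-13-carbaldehyde (the target), via iminium chloride 16 (not isolated)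
Conditions: POCl3 (1.2 equiv), DMF, 0 °C to rt; aq NaOH
Reagents that add atoms: N,N-dimethylformamide, CN(C)C=O; water, O
Why: Vilsmeier–Haack formylation: the chloroiminium ion attacks C13, the enamine-type β-carbon of ring D and the most nucleophilic site of the core, giving 16, whose basic hydrolysis releases the aldehyde while N12–H stays free.

## Compound list

1 | 4-bromofuran-2-carboxylic acid | OC(=O)c1cc(Br)co1 | starting material
2 | 4-bromo-2-iodofuran | Ic1cc(Br)co1 | intermediate
3 | indole-3-acetamide | NC(=O)Cc1c[nH]c2ccccc12 | starting material
4 | but-3-enal diethyl acetal (4,4-diethoxybut-1-ene) | C=CCC(OCC)OCC | starting material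
5 | N-(1-ethoxybut-3-en-1-yl)-2-(1H-indol-3-yl)acetamide (racemic, not isolated) | C=CCC(OCC)NC(=O)Cc1c[nH]c2ccccc12 | intermediate
6 | 1-allyl-1,2,4,9-tetrahydro-3H-pyrido[3,4-b]indol-3-one (racemic) | C=CCC1NC(=O)Cc2c1[nH]c1ccccc21 | intermediate
7 | tert-butyl 1-allyl-3-oxo-1,2,3,4-tetrahydro-9H-pyrido[3,4-b]indole-9-carboxylate (racemic) | C=CCC1NC(=O)Cc2c1n(C(=O)OC(C)(C)C)c1ccccc21 | intermediate
8 | tert-butyl 1-allyl-2-(4-bromofuran-2-yl)-3-oxo-1,2,3,4-tetrahydro-9H-pyrido[3,4-b]indole-9-carboxylate (racemic) | C=CCC1N(c2cc(Br)co2)C(=O)Cc2c1n(C(=O)OC(C)(C)C)c1ccccc21 | intermediate
9 | tert-butyl 3-bromo-6-oxo-1,2,6,7,12b,13-hexahydro-2,4a-epoxypyrido[1,2-a:3,4-b']diindole-12(13aH)-carboxylate (racemic, oxygen bridge from C2 to C4a, both C12b epimers possible, not isolated) | O=C1Cc2c(n(C(=O)OC(C)(C)C)c3ccccc23)C2CC3CC4OC3(C=C4Br)N12 | intermediate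
10 | tert-butyl 3-bromo-2-hydroxy-6-oxo-1,2,6,7,12b,13-hexahydro-12H-pyrido[1,2-a:3,4-b']diindole-12-carboxylate (racemic, both C2 epimers possible, not isolated) | O=C1Cc2c(n(C(=O)OC(C)(C)C)c3ccccc23)C2CC3=C(C=C(Br)C(O)C3)N12 | intermediate
11 | tert-butyl 3-bromo-6-oxo-6,7,12b,13-tetrahydro-12H-pyrido[1,2-a:3,4-b']diindole-12-carboxylate (racemic, not isolated) | O=C1Cc2c(n(C(=O)OC(C)(C)C)c3ccccc23)C2Cc3ccc(Br)cc3N12 | intermediate
12 | 3-bromo-7,12,12b,13-tetrahydro-6H-pyrido[1,2-a:3,4-b']diindol-6-one (racemic) | O=C1Cc2c([nH]c3ccccc23)C2Cc3ccc(Br)cc3N12 | intermediate
13 | 3-bromo-6,7,12b,13-tetrahydro-12H-pyrido[1,2-a:3,4-b']diindole (racemic) | Brc1ccc2c(c1)N1CCc3c([nH]c4ccccc34)C1C2 | intermediate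
14 | 3-bromo-6,7-dihydro-12H-pyrido[1,2-a:3,4-b']diindole (not isolated) | Brc1ccc2cc3n(CCc4c3[nH]c3ccccc43)c2c1 | intermediate
15 | 3-bromo-12H-pyrido[1,2-a:3,4-b']diindole | Brc1ccc2cc3c4[nH]c5ccccc5c4ccn3c2c1 | intermediate
16 | N-[(3-bromo-12H-pyrido[1,2-a:3,4-b']diindol-13-yl)methylidene]-N-methylmethanaminium chloride (not isolated) | C[N+](C)=Cc1c2ccc(Br)cc2n2ccc3c4ccccc4[nH]c3c12.[Cl-] | intermediate
17 | 3-bromo-12H-pyrido[1,2-a:3,4-b']diindole-13-carbaldehyde | O=Cc1c2ccc(Br)cc2n2ccc3c4ccccc4[nH]c3c12 | target

## Step count and least certain steps

Total step count: 8. Longest linear sequence: 7 steps (3 to 17 through steps 2–8); step 1 is a one-step branch that joins at step 4.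

**Step 5 (key step).** The reversible cycloaddition may stall with the unactivated alkene while the amidofuran slowly decomposes on long heating. The opened bridge may also follow the hydride-shift channel from C2 to the bromine-bearing C3 and then lose HBr, which would cost the bromine. The fallback sets out from 3 and returns at 11, and so at 12; it buys ring E as a benzene and forms the N5–C4a bond last. Wittig methoxymethylenation of purchased 4-bromo-2-iodobenzaldehyde (methoxymethyltriphenylphosphonium chloride, KOtBu, THF) gives 4-bromo-2-iodo-1-(2-methoxyvinyl)benzene F4. Compound 3 and F4 under the TFA conditions of step 2 should give 1-(4-bromo-2-iodobenzyl)-1,2,4,9-tetrahydro-3H-pyrido[3,4-b]indol-3-one F5. Boc2O and DMAP as in step 3 give tert-butyl 1-(4-bromo-2-iodobenzyl)-3-oxo-1,2,3,4-tetrahydro-9H-pyrido[3,4-b]indole-9-carboxylate F6. Intramolecular Goldberg amidation (CuI, N,N'-dimethylethylenediamine, K3PO4, dioxane, 60 °C) closes ring D at the C–I bond, leaves C–Br and gives 11, which TFA converts into 12.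

**Step 1.** Electrophilic iodination at the free C5–H may compete with ipso attack, decarboxylation may be incomplete, and the volatile, light-sensitive product may be lost on isolation. The fallback sets out from 1 and returns at 2; it uses a radical in place of an ionic decarboxylation. The acid chloride of 1 ((COCl)2, cat. DMF) and the sodium salt of N-hydroxypyridine-2-thione give 2-thioxopyridin-1(2H)-yl 4-bromofuran-2-carboxylate F1. Warming or irradiating F1 with iodoform should give 2 through the furyl radical (Barton decarboxylative iodination).

**Step 2.** The double bond may migrate into conjugation at the oxocarbenium or N-acyliminium stage to give a dienamide. Indole C2 may also add twice to the electrophile, and the cation may be captured by the alkene. The fallback sets out from 3 and returns at 6; it makes the alkene only after ring C exists. Compound 3 and malonaldehyde bis(dimethyl acetal) under TFA give 1-(2,2-dimethoxyethyl)-1,2,4,9-tetrahydro-3H-pyrido[3,4-b]indol-3-one F2. Aqueous formic acid unmasks 2-(3-oxo-2,3,4,9-tetrahydro-1H-pyrido[3,4-b]indol-1-yl)acetaldehyde F3. Wittig methylenation with excess Ph3P=CH2 in THF gives 6.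

**Step 4.** Oxidative coupling at the hindered lactam nitrogen may be slow, which would let the iodofuran decompose, the carbamate be lost or the C4–Br bond start to react. The fallback sets out from 7 and 2 and returns at 8; it changes the bond-forming manifold from a copper amidate to a Buchwald–Hartwig amidation. Zerovalent palladium from Pd2(dba)3 with Xantphos and Cs2CO3 in dioxane adds first to the C–I bond and binds the amidate afterwards. No new compound is involved.

**Step 7.** The quinone may over-oxidise the electron-rich product at C13 or C12b, oxygenate C7 if water is present, or fail to complete the second dehydrogenation. The fallback sets out from 13 and returns at 17; it reorders the endgame so that the last oxidation acts on a deactivated substrate. DDQ (1.05 equiv, rt) gives 14, which is isolated. Vilsmeier–Haack formylation at its free indole C3 position gives 3-bromo-6,7-dihydro-12H-pyrido[1,2-a:3,4-b']diindole-13-carbaldehyde F7. DDQ (1.1 equiv, dioxane, 80 °C) then removes the C6/C7 hydrogens and gives 17.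

## Further compounds

F1 | step 1 | 2-thioxopyridin-1(2H)-yl 4-bromofuran-2-carboxylate | O=C(ON1C=CC=CC1=S)c1cc(Br)co1
F2 | step 2 | 1-(2,2-dimethoxyethyl)-1,2,4,9-tetrahydro-3H-pyrido[3,4-b]indol-3-one (racemic) | COC(OC)CC1NC(=O)Cc2c1[nH]c1ccccc21
F3 | step 2 | 2-(3-oxo-2,3,4,9-tetrahydro-1H-pyrido[3,4-b]indol-1-yl)acetaldehyde (racemic) | O=CCC1NC(=O)Cc2c1[nH]c1ccccc21
F0 | step 4 | none | none
F4 | step 5 | 4-bromo-2-iodo-1-(2-methoxyvinyl)benzene (E/Z mixture) | COC=Cc1ccc(Br)cc1I
F5 | step 5 | 1-(4-bromo-2-iodobenzyl)-1,2,4,9-tetrahydro-3H-pyrido[3,4-b]indol-3-one (racemic) | O=C1Cc2c([nH]c3ccccc23)C(Cc2ccc(Br)cc2I)N1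
F6 | step 5 | tert-butyl 1-(4-bromo-2-iodobenzyl)-3-oxo-1,2,3,4-tetrahydro-9H-pyrido[3,4-b]indole-9-carboxylate (racemic) | O=C1Cc2c(n(C(=O)OC(C)(C)C)c3ccccc23)C(Cc2ccc(Br)cc2I)N1
F7 | step 7 | 3-bromo-6,7-dihydro-12H-pyrido[1,2-a:3,4-b']diindole-13-carbaldehyde | O=Cc1c2ccc(Br)cc2n2CCc3c4ccccc4[nH]c3c12
A1 | alternative 1 | N-{2-[3-(tert-butyldimethylsilyloxy)propanoyl]phenyl}-6-bromo-1H-indole-2-carboxamide | CC(C)(C)[Si](C)(C)OCCC(=O)c1ccccc1NC(=O)c1cc2ccc(Br)cc2[nH]1
A2 | alternative 1 | 6-bromo-3'-[2-(tert-butyldimethylsilyloxy)ethyl]-1H,1'H-2,2'-biindole | CC(C)(C)[Si](C)(C)OCCc1c([nH]c2ccccc12)-c1cc2ccc(Br)cc2[nH]1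
A3 | alternative 2 | 2-[1,1-dibromo-4-(6-bromo-1H-indol-1-yl)but-1-en-2-yl]aniline | Nc1ccccc1C(=C(Br)Br)CCn1ccc2ccc(Br)cc21
A4 | alternative 2 | 3-bromo-6,7-dihydro-12H-pyrido[1,2-a:3,4-b']diindole (identical with 14) | Brc1ccc2cc3n(CCc4c3[nH]c3ccccc43)c2c1
A5 | alternative 3 | 1-(4-bromo-2-nitrobenzyl)-9H-pyrano[3,4-b]indol-2-ium tetrafluoroborate | [O-][N+](=O)c1cc(Br)ccc1Cc1[o+]ccc2c3ccccc3[nH]c12.F[B-](F)(F)F
A6 | alternative 3 | 3-bromo-12H-pyrido[1,2-a:3,4-b']diindole (identical with 15) | Brc1ccc2cc3c4[nH]c5ccccc5c4ccn3c2c1
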